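**Assumption:** the target has no stereocentres and its only alkene carries two identical methyl groups, so it is achiral; "single enantiomer" is met trivially and no stereocontrol is needed.

## Retrosynthetic overview

1. Disconnect the quinone C2–O bond: the free 4-OH of a 3-prenyl naphthohydroquinone ester adds to 2-bromo-1,4-naphthoquinone with loss of bromide.
2. Disconnect the prenyl group: cross-metathesis of a C3-allyl group with 2-methyl-2-butene.
3. Disconnect the C3-allyl group: aromatic Claisen rearrangement of a 4-O-allyl ether, made by selective 4-O-allylation of methyl 1,4-dihydroxy-2-naphthoate (the 1-OH is tied up by hydrogen bonding to the ester).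
4. No rings are formed: both naphthalene units are bought intact.

The route is designed from known reaction types and has not been run; conditions are proposed, not literature-verified for these exact substrates.

## Route

**Step 1**
Reactants: 1, methyl 1,4-dihydroxy-2-naphthoate; 2, allyl bromide
Product: 3, methyl 4-(allyloxy)-1-hydroxy-2-naphthoate
Conditions: K2CO3 (1.1 equiv), allyl bromide (1.05 equiv), DMF, rt, Ar
Reagents that add atoms: allyl bromide, C=CCBr
Why: Williamson ether synthesis; the 1-OH is locked in a hydrogen bond to the ester carbonyl, so the free 4-OH should be alkylated selectively with one equivalent of base and electrophile.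

**Step 2**
Reactants: 3, methyl 4-(allyloxy)-1-hydroxy-2-naphthoate
Product: 4, methyl 3-allyl-1,4-dihydroxy-2-naphthoate
Conditions: degassed N,N-diethylaniline, 180 °C, Ar (sealed tube)
Reagents that add atoms: none
Why: aromatic Claisen rearrangement; C3 is the only ortho position bearing hydrogen, and the high C3–C4 bond order of the naphthalene makes the [3,3] shift easy.

**Step 3**
Reactants: 4, methyl 3-allyl-1,4-dihydroxy-2-naphthoate; 5, 2-methyl-2-butene
Product: 6, methyl 1,4-dihydroxy-3-(3-methylbut-2-en-1-yl)-2-naphthoate
Conditions: Grubbs II (5 mol%), 2-methyl-2-butene/CH2Cl2 (1:1), 40 °C, sealed, Ar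
Reagents that add atoms: 2-methyl-2-butene, CC=C(C)C (supplies the =CMe2 terminus in place of =CH2)
Why: olefin cross-metathesis of a terminal allyl arene with excess 2-methyl-2-butene is a standard allyl-to-prenyl conversion that tolerates free phenols and esters; the product alkene has no E/Z issue.

**Step 4**
Reactants: 6, methyl 1,4-dihydroxy-3-(3-methylbut-2-en-1-yl)-2-naphthoate; 7, 2-bromo-1,4-naphthoquinone
Product: 8, Rubioncolin C, methyl 4-[(1,4-dioxo-1,4-dihydronaphthalen-2-yl)oxy]-1-hydroxy-3-(3-methylbut-2-en-1-yl)-2-naphthoate
Conditions: K2CO3 (1.05 equiv), 7 (1.05 equiv), degassed DMF, 0 °C → rt, Ar, dark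
Reagents that add atoms: 2-bromo-1,4-naphthoquinone, O=C1C=C(Br)C(=O)c2ccccc12
Why: addition–elimination (vinylogous acyl substitution) of a phenoxide on a 2-haloquinone; the non-chelated 4-O should react in preference to the ester-bound 1-OH, and with C2/C3 of the nucleophile blocked only O-arylation is possible.

**Checks made**
- Atom balance: 6 (C17H18O4) + 7 (C10H5BrO2) − HBr = C27H22O6, the target formula.
- Substituent pattern of 8 matches the target SMILES: 1-OH, 2-CO2Me, 3-prenyl, 4-O-(quinon-2-yl), quinone C3–H.
- Functional-group survival: the methyl ester and chelated 1-OH are untouched throughout. The hydroquinones 4 and 6 are air-sensitive, so steps 2–4 are run degassed under argon. No acid is used after the prenyl group is installed, which avoids chroman formation.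
- Stereochemistry: none to set.

## Compound list

1 | methyl 1,4-dihydroxy-2-naphthoate | COC(=O)c1cc(O)c2ccccc2c1O | starting material
2 | allyl bromide | C=CCBr | starting material
3 | methyl 4-(allyloxy)-1-hydroxy-2-naphthoate | COC(=O)c1cc(OCC=C)c2ccccc2c1O | intermediate
4 | methyl 3-allyl-1,4-dihydroxy-2-naphthoate | COC(=O)c1c(CC=C)c(O)c2ccccc2c1O | intermediate
5 | 2-methyl-2-butene | CC=C(C)C | starting material
6 | methyl 1,4-dihydroxy-3-(3-methylbut-2-en-1-yl)-2-naphthoate | COC(=O)c1c(CC=C(C)C)c(O)c2ccccc2c1O | intermediate
7 | 2-bromo-1,4-naphthoquinone | O=C1C=C(Br)C(=O)c2ccccc12 | starting material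
8 | Rubioncolin C | COC(=O)c1c(CC=C(C)C)c(OC2=CC(=O)c3ccccc3C2=O)c2ccccc2c1O | target

## Summary

Total steps: 4. Longest linear sequence: 4 (from 1).

Steps most likely to fail, with fallbacks:

1. **Step 4 (aryloxyquinone formation).** Risks are redox exchange between hydroquinone 6 and bromoquinone 7 (the oxidised prenylquinone then cyclises to mollugin under base) and competing 1-O-arylation. Fallback: protect the 1-OH of 3 as a MOM ether before the Claisen step, so that steps 2–3 deliver a mono-phenol with only the 4-OH free, which cannot be oxidised to a quinone. Couple that with 7, then remove the chelation-activated MOM group with MgBr2·OEt2 or TFA/CH2Cl2 (two extra steps).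

2. **Step 3 (cross-metathesis on a free hydroquinone).** Risks are catalyst deactivation and Ru–H isomerisation of the allyl group to propenyl. Fallback: drop the allyl/metathesis sequence. Alkylate the 4-OH of 1 with 3-chloro-3-methyl-1-butyne (K2CO3, KI, cat. CuI), semi-hydrogenate with Lindlar catalyst to the 1,1-dimethylallyl ether, and run the Claisen rearrangement, which gives the C3-prenyl group of 6 directly.

3. **Step 2 (high-temperature Claisen giving an oxidisable hydroquinone).** Risks are oxidation or cyclisation to a dihydronaphthofuran. Fallback: form the C3–C bond by cross-coupling. Stille-couple methyl 3-bromo-1,4-dimethoxy-2-naphthoate with tributyl(prenyl)stannane, oxidise with CAN to 2-methoxycarbonyl-3-prenyl-1,4-naphthoquinone, and reduce with Na2S2O4 to 6.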